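**Plan**
- Retrosynthesis: the two methyl groups on C11 are traced back to a lactone carbonyl (gem-dimethyl ⇐ spirocyclopropane ⇐ enol ether ⇐ C11=O). The C2′–O bond of the oxocine is then cut by removing the ring oxygen (aryl lactone ⇐ aryl ketone), followed by C2′–C11 (Heck), O1–C2 and C2–C3 of the pyranone (Baker–Venkataraman) and the A-ring acyl bond.
- Enabling feature: in the eight-membered ring the unit C2′–O–C11 is a C2′–C11 bond carrying one extra oxygen. The oxocine is therefore a benzocycloheptenone fused to the flavone C2=C3 bond plus one inserted atom, with the B-ring carbon C2′ as the migrating terminus.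
- Forward order: acylphloroglucinol A ring → pyranone C ring (flavone) → seven-membered carbocycle by 7-exo Heck closure and C=CH2 → C=O cleavage → eight-membered aryl lactone by oxygen insertion → C11 gem-dimethyl group, then deprotection.
- Stereochemistry: the target has no stereocentre, so nothing has to be set; the two stereogenic intermediates are racemic, not isolated, and lose their stereocentre within the same step.
- Numbering: flavone numbering for rings A, C and B; the bridge is C3–C13H2–C12H2–C11–O–C2′.

Key step: step 9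

Remark: the target SMILES holds no stereogenic centre, and the twisted C2–C1′ axis of the oxocine is assumed to invert freely at room temperature, so the "single enantiomer" is the achiral compound itself.

**Route**

Step 1
Reactants: 1 phloroglucinol (anhydrous); 2 hex-5-enoic acid
Product: 4 1-(2,4,6-trihydroxyphenyl)hex-5-en-1-one, via hex-5-enoyl chloride 3 (not isolated)
Conditions: 2, (COCl)2, cat. DMF, CH2Cl2, 0 °C → rt, evaporate; then 1, AlCl3 (3.5 equiv), CH2Cl2–PhNO2, 0 °C → rt; aq HCl work-up
Reagents that add atoms: none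
Why: Friedel–Crafts C-acylation of the threefold-activated, symmetrical arene (regiochemistry is trivial) should proceed at or below room temperature, where an isolated monosubstituted alkene, the least acid-sensitive alkene class, is expected to stay untouched.

Step 2
Reactants: 4 1-(2,4,6-trihydroxyphenyl)hex-5-en-1-one
Product: 5 1-(2,6-dihydroxy-4-methoxyphenyl)hex-5-en-1-one
Conditions: Me2SO4 (1.0 equiv), K2CO3 (1.0 equiv), acetone, rt → 40 °C
Reagents that add atoms: dimethyl sulfate, COS(=O)(=O)OC
Why: Williamson methylation with one equivalent of base and electrophile should take the 4-OH, the most acidic and the only non-chelated hydroxyl, because both ortho hydroxyls are hydrogen-bonded to the ketone.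

Step 3
Reactants: 5 1-(2,6-dihydroxy-4-methoxyphenyl)hex-5-en-1-one
Product: 6 1-[2-(benzyloxy)-6-hydroxy-4-methoxyphenyl]hex-5-en-1-one
Conditions: BnBr (1.05 equiv), K2CO3, acetone, reflux
Reagents that add atoms: benzyl bromide, BrCc1ccccc1
Why: Williamson benzylation should stop after one ortho hydroxyl, since the remaining one stays chelated to the carbonyl and is far less nucleophilic.

Step 4
Reactants: 7 2-bromo-4-hydroxybenzoic acid
Product: 9 4-(benzyloxy)-2-bromobenzoic acid, via benzyl 4-(benzyloxy)-2-bromobenzoate 8 (not isolated)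
Conditions: BnBr (2.3 equiv), K2CO3, DMF, 60 °C; then aq NaOH, MeOH–THF, 60 °C; HCl to pH 2
Reagents that add atoms: benzyl bromide, BrCc1ccccc1
Why: exhaustive O-benzylation followed by saponification removes only the benzyl ester, because the aryl benzyl ether is inert to hydroxide.

Step 5
Reactants: 9 4-(benzyloxy)-2-bromobenzoic acid; 6 1-[2-(benzyloxy)-6-hydroxy-4-methoxyphenyl]hex-5-en-1-one
Product: 11 3-(benzyloxy)-2-(hex-5-enoyl)-5-methoxyphenyl 4-(benzyloxy)-2-bromobenzoate, via 4-(benzyloxy)-2-bromobenzoyl chloride 10 (not isolated)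
Conditions: 9, (COCl)2, cat. DMF, CH2Cl2, rt, evaporate; then 6, Et3N, DMAP (cat.), CH2Cl2, 0 °C → rt
Reagents that add atoms: none
Why: acid chloride formation and DMAP-catalysed O-acylation of the chelated phenol is the standard entry to Baker–Venkataraman substrates and tolerates the ortho bromine.

Step 6
Reactants: 11 3-(benzyloxy)-2-(hex-5-enoyl)-5-methoxyphenyl 4-(benzyloxy)-2-bromobenzoate
Product: 13 5-(benzyloxy)-2-[4-(benzyloxy)-2-bromophenyl]-3-(but-3-en-1-yl)-7-methoxy-4H-chromen-4-one, via β-diketone 12 (not isolated)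
Conditions: KOtBu (2.2 equiv), THF, 0 °C → rt; AcOH quench, evaporate; then TsOH·H2O (0.2 equiv), toluene, 90 °C (Dean–Stark)
Reagents that add atoms: none
Why: Baker–Venkataraman rearrangement (the ketone enolate takes the aroyl group from the neighbouring aryl ester through a six-membered transition state) followed by acid-catalysed cyclodehydration of the phenol onto the aroyl carbonyl should give the 3-alkylflavone, with catalytic TsOH chosen to spare the alkene and the benzyl ethers.

Step 7
Reactants: 13 5-(benzyloxy)-2-[4-(benzyloxy)-2-bromophenyl]-3-(but-3-en-1-yl)-7-methoxy-4H-chromen-4-one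
Product: 14 11-methylene carbocycle (5-benzyloxy-7-methoxyflavone with 4′-OBn whose C3 and C2′ are joined by a CH2CH2C(=CH2) bridge in a seven-membered ring)
Conditions: Pd(OAc)2 (10 mol %), PPh3 (25 mol %), Ag2CO3 (1.5 equiv), MeCN, 80 °C
Reagents that add atoms: none
Why: intramolecular Mizoroki–Heck reaction, in which oxidative addition at C2′–Br, 7-exo-trig carbopalladation of the terminal alkene and elimination of the single available β-hydrogen give the exocyclic methylene; phosphine/silver conditions favour exo closure and suppress Pd–H isomerisation into the ring.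

Step 8
Reactants: 14 11-methylene carbocycle
Product: 16 C11 ketone (5-benzyloxy-7-methoxyflavone with 4′-OBn whose C3 and C2′ are joined by a CH2CH2C(=O) bridge in a seven-membered ring), via 11-hydroxy-11-(hydroxymethyl) diol 15 (not isolated)
Conditions: OsO4 (3 mol %), NaIO4 (4 equiv), 2,6-lutidine (2 equiv), dioxane–H2O 3:1, rt
Reagents that add atoms: osmium tetroxide, O=[Os](=O)(=O)=O; sodium periodate, [Na+].[O-]I(=O)(=O)=O
Why: Lemieux–Johnson oxidation, in which OsO4 dihydroxylates the electron-rich 1,1-disubstituted styrene-type alkene and periodate cleaves the diol, while the tetrasubstituted, electron-poor chromone C2=C3 bond should not react.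

Step 9
Reactants: 16 C11 ketone
Product: 17 eight-membered aryl lactone (5-benzyloxy-7-methoxyflavone with 4′-OBn whose C3 and C2′ are joined by a CH2CH2C(=O)O bridge, oxygen on C2′)
Conditions: mCPBA (3 equiv), TFA (1 equiv), CH2Cl2, 0 °C → rt, dark
Reagents that add atoms: 3-chloroperbenzoic acid, OOC(=O)c1cccc(Cl)c1
Why: Baeyer–Villiger oxidation: acid-catalysed addition of the peracid to the C11 carbonyl gives the Criegee adduct, in which the B-ring carbon C2′ lying antiperiplanar to the O–O bond shifts from C11 to oxygen as 3-chlorobenzoate departs, creating the C2′–O bond. The closest known reaction type is the peracid ring expansion of 1-tetralones and 1-benzosuberones to benzoxepinones and benzoxocinones with aryl migration. The eight-membered ring arises by one-atom enlargement of the existing seven-membered ring (7 → 8), so no medium-ring cyclisation event and no entropy of closure are involved. No stereocentre is formed. The selectivity needed is migration of the sp2 carbon C2′ in preference to the primary C12 methylene; it rests on the usual aryl-over-primary-alkyl aptitude, on π-participation of the B ring that the acid co-catalyst accentuates, and on the twist of the seven-membered ring, which takes C11=O out of conjugation and aligns the C11–C2′ bond with the peroxide bond. The C4 carbonyl is a vinylogous ester that does not add peracid, the tetrasubstituted electron-poor C2=C3 bond should not be epoxidised, and benzyl ethers are inert.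

Step 10
Reactants: 17 eight-membered aryl lactone
Product: 18 11-methylene oxocine (cyclic aryl enol ether; bridge CH2CH2C(=CH2)O)
Conditions: Tebbe reagent (1.2 equiv), pyridine (cat.), THF–toluene, −40 → 0 °C; aq NaOH quench; Et3N-deactivated silica
Reagents that add atoms: Tebbe reagent, C[Al-]1(C)C[Ti]([Cl+]1)(C1C=CC=C1)C1C=CC=C1
Why: Tebbe methylenation, in which the titanium methylidene adds [2+2] to the activated aryl-ester carbonyl and cycloreverts with Ti=O formation; at low temperature the C4 carbonyl, a vinylogous ester flanked by 5-OBn and the C3 substituent, should react much more slowly.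

Step 11
Reactants: 18 11-methylene oxocine
Product: 19 5,4′-di-O-benzyl spirocyclopropane (cyclopropane spiro-fused at C11 of the oxocine)
Conditions: Et2Zn (5 equiv), CH2I2 (10 equiv), CH2Cl2, 0 °C → rt
Reagents that add atoms: diiodomethane, ICI
Why: Simmons–Smith cyclopropanation (Furukawa variant), in which the electrophilic zinc carbenoid adds to the electron-rich 1,1-disubstituted aryl enol ether and leaves the electron-poor chromone alkene alone; excess Et2Zn buffers Lewis-acidic zinc iodide.

Step 12
Reactants: 19 5,4′-di-O-benzyl spirocyclopropane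
Product: 20 5,4′-dihydroxy spirocyclopropane (cyclointegrin in which the two methyl carbons on C11 are linked as a cyclopropane)
Conditions: H2 (1 atm), 10 % Pd/C, EtOAc–MeOH, rt
Reagents that add atoms: none
Why: catalytic hydrogenolysis of aryl benzyl ethers over palladium, which at 1 atm should leave the cyclopropane and the tetrasubstituted C2=C3 bond intact.

Step 13
Reactants: 20 5,4′-dihydroxy spirocyclopropane
Product: 21 cyclointegrin
Conditions: H2 (1–3 atm), PtO2, AcOH, rt
Reagents that add atoms: none
Why: hydrogenolysis of a 1,1-disubstituted cyclopropane over Adams catalyst, in which the least hindered distal CH2–CH2 bond is cleaved, so the spirocyclopropane should open to the gem-dimethyl group on C11.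

**Compound list**

1 | phloroglucinol (benzene-1,3,5-triol) | Oc1cc(O)cc(O)c1 | starting material
2 | hex-5-enoic acid | C=CCCCC(=O)O | starting material
3 | hex-5-enoyl chloride | C=CCCCC(=O)Cl | intermediate
4 | 1-(2,4,6-trihydroxyphenyl)hex-5-en-1-one | C=CCCCC(=O)c1c(O)cc(O)cc1O | intermediate
5 | 1-(2,6-dihydroxy-4-methoxyphenyl)hex-5-en-1-one | C=CCCCC(=O)c1c(O)cc(OC)cc1O | intermediate
6 | 1-[2-(benzyloxy)-6-hydroxy-4-methoxyphenyl]hex-5-en-1-one | C=CCCCC(=O)c1c(O)cc(OC)cc1OCc1ccccc1 | intermediate
7 | 2-bromo-4-hydroxybenzoic acid | O=C(O)c1ccc(O)cc1Br | starting material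
8 | benzyl 4-(benzyloxy)-2-bromobenzoate | O=C(OCc1ccccc1)c1ccc(OCc2ccccc2)cc1Br | intermediate
9 | 4-(benzyloxy)-2-bromobenzoic acid | O=C(O)c1ccc(OCc2ccccc2)cc1Br | intermediate
10 | 4-(benzyloxy)-2-bromobenzoyl chloride | O=C(Cl)c1ccc(OCc2ccccc2)cc1Br | intermediate
11 | 3-(benzyloxy)-2-(hex-5-enoyl)-5-methoxyphenyl 4-(benzyloxy)-2-bromobenzoate | C=CCCCC(=O)c1c(OC(=O)c2ccc(OCc3ccccc3)cc2Br)cc(OC)cc1OCc1ccccc1 | intermediate
12 | 1-[2-(benzyloxy)-6-hydroxy-4-methoxyphenyl]-3-[4-(benzyloxy)-2-bromophenyl]-2-(but-3-en-1-yl)propane-1,3-dione (racemic, enolisable) | C=CCCC(C(=O)c1c(O)cc(OC)cc1OCc1ccccc1)C(=O)c1ccc(OCc2ccccc2)cc1Br | intermediate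
13 | 5-(benzyloxy)-2-[4-(benzyloxy)-2-bromophenyl]-3-(but-3-en-1-yl)-7-methoxy-4H-chromen-4-one | COc1cc(OCc2ccccc2)c2c(=O)c(CCC=C)c(-c3ccc(OCc4ccccc4)cc3Br)oc2c1 | intermediate
14 | 11-methylene carbocycle: 5-benzyloxy-7-methoxyflavone, 4′-OBn, C3 and C2′ joined by CH2CH2C(=CH2) (seven-membered ring) | COc1cc(OCc2ccccc2)c2c(=O)c3c(oc2c1)-c1ccc(OCc2ccccc2)cc1C(=C)CC3 | intermediate
15 | 11-hydroxy-11-(hydroxymethyl) diol of 14 (racemic) | COc1cc(OCc2ccccc2)c2c(=O)c3c(oc2c1)-c1ccc(OCc2ccccc2)cc1C(O)(CO)CC3 | intermediate
16 | C11 ketone: 5,4′-di-O-benzyl flavone-fused seven-membered aryl ketone, bridge CH2CH2C(=O) | COc1cc(OCc2ccccc2)c2c(=O)c3c(oc2c1)-c1ccc(OCc2ccccc2)cc1C(=O)CC3 | intermediate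
17 | eight-membered aryl lactone: 5,4′-di-O-benzyl-11-oxo-11-bis(demethyl)cyclointegrin, bridge CH2CH2C(=O)O | COc1cc(OCc2ccccc2)c2c(=O)c3c(oc2c1)-c1ccc(OCc2ccccc2)cc1OC(=O)CC3 | intermediate
18 | 11-methylene oxocine (cyclic aryl enol ether), 5,4′-di-O-benzyl | COc1cc(OCc2ccccc2)c2c(=O)c3c(oc2c1)-c1ccc(OCc2ccccc2)cc1OC(=C)CC3 | intermediate
19 | 5,4′-di-O-benzyl spirocyclopropane (cyclopropane spiro at C11) | COc1cc(OCc2ccccc2)c2c(=O)c3c(oc2c1)-c1ccc(OCc2ccccc2)cc1OC1(CC1)CC3 | intermediate
20 | 5,4′-dihydroxy spirocyclopropane | COc1cc(O)c2c(=O)c3c(oc2c1)-c1ccc(O)cc1OC1(CC1)CC3 | intermediate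
21 | cyclointegrin | COc1cc(O)c2c(=O)c3c(oc2c1)-c1ccc(O)cc1OC(C)(C)CC3 | target

**Step count**

Total: 13 steps. Longest linear sequence: 12 steps (steps 1–3 and 5–13 from phloroglucinol); the B-ring acid 9 takes one step (step 4) and joins at step 5.

**Steps most likely to fail**

1. Step 9 (Baeyer–Villiger). The C12 methylene may migrate in place of C2′, because the migrating aryl carbon carries an ortho chromonyl group and only a meta alkoxy group. Peracid addition to the hindered, twisted ketone may also be slow enough for electrophilic hydroxylation of the A ring to intervene. The fallback sets out from bromoflavone 13 and comes back at lactone 17, forming the C2′–O bond by C–B oxidation and closing the ring by acylation. Miyaura borylation of 13 (B2pin2, Pd(dppf)Cl2, KOAc, dioxane, 90 °C) would give the aryl pinacol boronate F1, and oxidation with NaBO3·4H2O in THF–H2O the 2′-phenol F2. Lemieux–Johnson cleavage of the butenyl chain (OsO4 cat., NaIO4, 2,6-lutidine) would pass through the terminal diol F3 to the aldehyde F4, and Pinnick oxidation (NaClO2, NaH2PO4, 2-methyl-2-butene) would give the propanoic acid F5. Lactonisation of F5 at high dilution (2-chloro-1-methylpyridinium iodide, Et3N, MeCN, reflux) would join the acid to the 2′-OH and deliver 17.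

2. Step 10 (Tebbe methylenation). The titanium methylidene may also attack the C4 carbonyl, and the aryl enol ether may be opened hydrolytically during isolation. The fallback sets out from lactone 17 and comes back at the target 21; it gives up the intact ring and recloses it. MeMgBr (excess, THF, −78 → −20 °C), which should take the activated aryl ester well before the hindered vinylogous ester, would open 17 to the 2′-phenol tertiary alcohol F6. Hydrogenolysis (H2, Pd/C) would give the debenzylated triol alcohol F7. Acid-catalysed cycloetherification (TsOH or Amberlyst-15, warm 1,2-dichloroethane) would let the 2′-OH capture the tertiary cation and close the oxocine to 21; the eight-membered closure is the uncertain point of this fallback.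

3. Step 13 (cyclopropane hydrogenolysis). Over platinum in acetic acid the phenolic rings or the C2=C3 bond may be reduced, a proximal cyclopropane bond may cleave in place of the distal one, or the acid may open the cyclopropyl ether. The fallback sets out from enol ether 18 and comes back at the target 21. Markovnikov addition of methanol (PPTS cat., MeOH–CH2Cl2, 0 °C) would give the mixed methyl aryl ketal F8 (racemic). AlMe3 (CH2Cl2, −78 → 0 °C) would ionise the methoxy group and deliver methyl to the cyclic oxocarbenium ion, giving 5,4′-di-O-benzylcyclointegrin F9. Hydrogenolysis (H2, Pd/C, EtOAc–MeOH) would then give 21.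

**Further compounds**

F1 | step 9 | 5-(benzyloxy)-2-[4-(benzyloxy)-2-(4,4,5,5-tetramethyl-1,3,2-dioxaborolan-2-yl)phenyl]-3-(but-3-en-1-yl)-7-methoxy-4H-chromen-4-one | COc1cc(OCc2ccccc2)c2c(=O)c(CCC=C)c(-c3ccc(OCc4ccccc4)cc3B3OC(C)(C)C(C)(C)O3)oc2c1
F2 | step 9 | 5-(benzyloxy)-2-[4-(benzyloxy)-2-hydroxyphenyl]-3-(but-3-en-1-yl)-7-methoxy-4H-chromen-4-one | COc1cc(OCc2ccccc2)c2c(=O)c(CCC=C)c(-c3ccc(OCc4ccccc4)cc3O)oc2c1
F3 | step 9 | 5-(benzyloxy)-2-[4-(benzyloxy)-2-hydroxyphenyl]-3-(3,4-dihydroxybutyl)-7-methoxy-4H-chromen-4-one (racemic) | COc1cc(OCc2ccccc2)c2c(=O)c(CCC(O)CO)c(-c3ccc(OCc4ccccc4)cc3O)oc2c1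
F4 | step 9 | 3-{5-(benzyloxy)-2-[4-(benzyloxy)-2-hydroxyphenyl]-7-methoxy-4-oxo-4H-chromen-3-yl}propanal | COc1cc(OCc2ccccc2)c2c(=O)c(CCC=O)c(-c3ccc(OCc4ccccc4)cc3O)oc2c1
F5 | step 9 | 3-{5-(benzyloxy)-2-[4-(benzyloxy)-2-hydroxyphenyl]-7-methoxy-4-oxo-4H-chromen-3-yl}propanoic acid | COc1cc(OCc2ccccc2)c2c(=O)c(CCC(=O)O)c(-c3ccc(OCc4ccccc4)cc3O)oc2c1
F6 | step 10 | 5-(benzyloxy)-2-[4-(benzyloxy)-2-hydroxyphenyl]-3-(3-hydroxy-3-methylbutyl)-7-methoxy-4H-chromen-4-one | COc1cc(OCc2ccccc2)c2c(=O)c(CCC(C)(C)O)c(-c3ccc(OCc4ccccc4)cc3O)oc2c1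
F7 | step 10 | 2-(2,4-dihydroxyphenyl)-5-hydroxy-3-(3-hydroxy-3-methylbutyl)-7-methoxy-4H-chromen-4-one | COc1cc(O)c2c(=O)c(CCC(C)(C)O)c(-c3ccc(O)cc3O)oc2c1
F8 | step 13 | 5,4′-di-O-benzyl-11-methoxy-11-methyl oxocine (mixed methyl aryl ketal, racemic) | COc1cc(OCc2ccccc2)c2c(=O)c3c(oc2c1)-c1ccc(OCc2ccccc2)cc1OC(C)(OC)CC3
F9 | step 13 | 5,4′-di-O-benzylcyclointegrin | COc1cc(OCc2ccccc2)c2c(=O)c3c(oc2c1)-c1ccc(OCc2ccccc2)cc1OC(C)(C)CC3
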